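The constants were drawn at random within sensible limits; no experiment stands behind them.

If I ask what stands at the end of these flasks, I need two sums: how much intermediate is made and how hard it is drained.

in all of them: substrate 12 mM; free catalyst 8.2 mol%; second catalyst 0.15 mol% (in portions, 3); added ligand 3.9 mM; time 25 h

|  | partner | remark |
|---|---|---|
| epsilon | 0.600 equiv | the portions of second catalyst follow each other after 8.0 h, the first at the start |
| theta | 1.00 equiv | the portions of second catalyst follow each other after 8.0 h, the first at the start |
| alpha | 1.50 equiv | the portions of second catalyst follow each other after 8.0 h, the first at the start |

    free catalyst + added ligand ⇌ idle complex (K1 = 16000 /M, k1 = 0.98 /M/min)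
    partner + second catalyst + intermediate → second catalyst + product (k2 = 12000 /M²/min)
    substrate + free catalyst → free catalyst + intermediate (k3 = 1.1 /M/min)

1. amount of intermediate at the end, in percent of the substrate charged for epsilon, theta, alpha, in this order
2. how the row runs (hardly changes / rises all the way / falls all the way / falls, then rises / rises, then falls)

- "hardly changes" means that all values lie within two and a half points (for a concentration: within two and a half percent of the largest)
- run time (epsilon): 25 h

I start from the smaller of the binding pair, free catalyst at 0.984 mM against 3.9 mM of added ligand. Its balance is free catalyst plus idle complex equals charge, and the equilibrium constant times the ligand charge, 62, tips that balance towards idle complex. With the ligand held at its charge, free catalyst lasts about 4.36 h, which makes the substrate's logarithmic loss 0.283. So I reckon 24.7% of the substrate becomes intermediate, the same in each flask, as partner enters neither step.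

At any moment the intermediate decays pseudo-first-order. Second catalyst stands 17.0 h on average over its portions, so the rate constant times partner charge times second catalyst charge times that time comes to 1.59 for epsilon, 2.64 for theta and 3.97 for alpha. I call this the drain number: the logarithmic loss of intermediate if all of it stood there from the start and partner never fell.

Two extreme flasks bracket the row. With no drain, each keeps 24.7%. With the full drain number, they end at 5.04%, 1.76% and 0.466%. Intermediate keeps forming for about 4.36 h, which is shorter than the run but not negligible, so some of it misses the early drain and the real flasks must stand above that floor. I commit to a row that falls throughout.

The forecast gives 10.4%, 5% and 2%, so falls all the way: the later portions “drain that intermediate roughly in proportion to the partner concentration”. It counts about 30 percent made, above my 24.7%.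

The flasks give 9.92%, 4.77% and 2.05%, so falls all the way.

In epsilon 28.9% of the substrate has gone, so the drain actually suffered is 1.07, a share of 0.675 of the drain number. Applied to alpha, which has lost the same substrate, that share gives 1.99%, and alpha stands at 2.05%. One change that does take the forecast's epsilon value away is removing the binding of free catalyst: in the run without that binding, epsilon ends at 41.9% instead of 9.92%.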